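**Retrosynthetic overview**
1. The ten-membered ring is closed last by ring-closing metathesis at C1=C10 (ring-cis olefin); the γ-lactone is already in place.
2. C8–C9: catalyst-controlled allylation of a C8 aldehyde with a 2-(acetoxymethyl)allyl stannane (brings C9, C10, C14–OAc), then angeloylation of C8–OH.
3. Key bond C7–C8: 2-lithio-1,3-dithiane (formyl anion) adds to C7 of a 5-alkenyl butenolide anti to C6; the enolate is trapped with Me2N=CH2+ I− to give the α-methylene lactone in the same operation.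
4. Butenolide (first ring): asymmetric alkynylation of a (Z)-enal with methyl propiolate, cis-semihydrogenation, lactonisation.
5. (Z)-Enal: anti-carboalumination/iodination of (S)-hex-1-en-5-yn-3-ol (acrolein + propargyl bromide, kinetic resolution), silylation, Li–I exchange/formylation.

Assumption: C1–C15 are germacrane labels for the ring carbons only; in steps 6 and 12 the ligand antipode named is the one expected to give the drawn carbinol, and its mirror image is used if the opposite sense is found. TBS = tert-butyldimethylsilyl.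

**Step 1**
Reactants: 1 acrolein; 2 propargyl bromide
Product: 3 (±)-hex-1-en-5-yn-3-ol
Conditions: Zn dust, THF/sat. aq. NH4Cl, 0 °C
Reagents that add atoms: none
Why: Zinc Barbier propargylation, in which the allenyl/propargyl zinc species adds 1,2 to the enal (SE2') to give the homopropargylic alcohol as a racemate that is resolved in step 2.

**Step 2**
Reactants: 3
Product: 4 (S)-hex-1-en-5-yn-3-ol
Conditions: Ti(OiPr)4 (10 mol %), D-(−)-DIPT (15 mol %), t-BuOOH (0.6 equiv), 4 Å MS, CH2Cl2, −20 °C; unreacted alcohol recovered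
Reagents that add atoms: none
Why: Sharpless kinetic resolution, in which D-(−)-tartrate epoxidises the (R)-allylic alcohol fast (erythro epoxy alcohol) and leaves the (S)-alcohol in high ee at about 55–60% conversion, which sets C2.

**Step 3**
Reactants: 4
Product: 6 (3S,5Z)-6-iodo-5-methylhexa-1,5-dien-3-ol, via chelated Z-alkenylalane 5 (not isolated)
Conditions: Me3Al (3 equiv), Cp2ZrCl2 (25 mol %), (CH2Cl)2, 23 °C then 80 °C; I2, THF, −30 to 0 °C; aq. NaHCO3/Na2S2O3 work-up
Reagents that add atoms: trimethylaluminium, C[Al](C)C; iodine, [I][I]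
Why: Negishi Zr-catalysed methylalumination adds Me–Al syn across the terminal alkyne, the aluminium alkoxide then drives chelation-controlled isomerisation to the Z alkenylalane, and iodinolysis with retention gives the Z trisubstituted vinyl iodide that fixes the C4=C5 geometry.

**Step 4**
Reactants: 6
Product: 7 tert-butyl{[(3S,5Z)-6-iodo-5-methylhexa-1,5-dien-3-yl]oxy}dimethylsilane
Conditions: TBSCl, imidazole, DMF, 23 °C
Reagents that add atoms: tert-butyldimethylsilyl chloride, CC(C)(C)[Si](C)(C)Cl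
Why: Standard silyl ether formation masks the C2 hydroxyl through the organolithium, organozinc and acylation steps.

**Step 5**
Reactants: 7
Product: 9 (2Z,5S)-5-(TBS-oxy)-3-methylhepta-2,6-dienal, via Z-vinyllithium 8 (not isolated)
Conditions: t-BuLi (2.1 equiv), Et2O, −78 °C; DMF, −78 to 0 °C; aq. work-up
Reagents that add atoms: N,N-dimethylformamide, CN(C)C=O
Why: Iodine–lithium exchange proceeds with retention of olefin geometry and Bouveault formylation of the vinyllithium gives the Z enal.

**Step 6**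
Reactants: 9; 10 methyl propiolate
Product: 12 methyl (4R,5Z,8S)-8-(TBS-oxy)-4-hydroxy-6-methyldeca-5,9-dien-2-ynoate, via zinc acetylide 11 (not isolated)
Conditions: (S,S)-ProPhenol (20 mol %), Ph3P=O (40 mol %), Me2Zn (3 equiv), toluene, 4 °C; aq. work-up
Reagents that add atoms: none
Why: Trost dinuclear zinc–ProPhenol alkynylation, in which the chiral Zn2 catalyst delivers the zinc acetylide to the Si face of the enal carbonyl and sets C6 (R) under catalyst control.

**Step 7**
Reactants: 12
Product: 14 (5S)-5-[(1Z,4S)-4-(TBS-oxy)-2-methylhexa-1,5-dien-1-yl]furan-2(5H)-one, via Z-hydroxy enoate 13 (not isolated)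
Conditions: H2 (1 atm), Pd/CaCO3 poisoned with Pb(OAc)2, quinoline, EtOAc, 0 °C, stopped at 1 equiv H2; then PPTS (cat.), CH2Cl2, 23 °C
Reagents that add atoms: none
Why: Lindlar-type cis-semihydrogenation of the activated ynoate (faster than the unactivated alkenes) gives the Z γ-hydroxy enoate, which lactonises to the butenolide without touching C6 (the descriptor changes to S only through CIP priorities).

**Step 8**
Reactants: 14; 15 1,3-dithiane
Product: 19 (4S,5R)-5-[(1Z,4S)-4-(TBS-oxy)-2-methylhexa-1,5-dien-1-yl]-4-(1,3-dithian-2-yl)-3-methylideneoxolan-2-one, via 2-lithio-1,3-dithiane 16 (not isolated), via lithium enolate 17 (not isolated), via Mannich base 18 (not isolated)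
Conditions: 15, n-BuLi, THF, −30 °C; HMPA (2 equiv), then 14, −78 °C; Me2N=CH2+ I− (3 equiv), −78 to 0 °C; then MeI, MeOH, 23 °C; aq. NaHCO3
Reagents that add atoms: N,N-dimethylmethyleneiminium iodide, C=[N+](C)C.[I-]
Why: Corey–Seebach umpolung in a tandem Michael/Mannich sequence, in which the sulfur-stabilised formyl anion adds 1,4 to the butenolide on the face opposite the C6 alkenyl group (C7 set trans to C6, HMPA favouring conjugate addition), the lithium enolate is trapped at C11 by the iminium salt, and N-methylation with Hofmann-type elimination unveils the α-methylene lactone.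

**Step 9**
Reactants: 19
Product: 20 (2R,3S)-2-[(1Z,4S)-4-(TBS-oxy)-2-methylhexa-1,5-dien-1-yl]-4-methylidene-5-oxooxolane-3-carbaldehyde
Conditions: PhI(OCOCF3)2 (1.5 equiv), MeCN/H2O 9:1, 0 °C, 10 min; used crude at once
Reagents that add atoms: water, O
Why: Oxidative dithioacetal hydrolysis with a hypervalent iodine reagent is fast at 0 °C, spares the alkenes, silyl ether and enoate, and its base-free conditions keep C7 and the exocyclic methylene from isomerising.

**Step 10**
Reactants: 21 3-chloro-2-(chloromethyl)prop-1-ene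
Product: 22 tributyl[2-(chloromethyl)prop-2-en-1-yl]stannane
Conditions: Bu3SnH, LDA (from i-Pr2NH, n-BuLi), THF, 0 °C; then 21 (3 equiv), −78 °C
Reagents that add atoms: tributyltin hydride, CCCC[SnH](CCCC)CCCC
Why: Nucleophilic substitution of one allylic chloride by tributylstannyllithium, with excess of the symmetrical dichloride suppressing double substitution.

**Step 11**
Reactants: 22
Product: 23 2-[(tributylstannyl)methyl]prop-2-en-1-yl acetate
Conditions: KOAc, n-Bu4NI (cat.), DMF, 40 °C
Reagents that add atoms: potassium acetate, CC(=O)[O-].[K+]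
Why: SN2 displacement of the remaining allylic chloride by acetate gives the bifunctional allylstannane.

**Step 12**
Reactants: 20; 23
Product: 24 (4R,5R)-4-[(1R)-3-(acetoxymethyl)-1-hydroxybut-3-en-1-yl]-5-[(1Z,4S)-4-(TBS-oxy)-2-methylhexa-1,5-dien-1-yl]-3-methylideneoxolan-2-one
Conditions: (R)-BINOL (20 mol %), Ti(OiPr)4 (10 mol %), 4 Å MS, CH2Cl2, −20 °C; aq. NaHCO3
Reagents that add atoms: none
Why: Keck catalytic asymmetric allylation, in which the BINOL–Ti(OiPr)4 catalyst directs the 2-substituted allylstannane (the 2-chloromethyl analogue is an established partner) to the Re face of the aldehyde to give the (8R)-carbinol under catalyst control, with the C14 allylic acetate arriving intact.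

**Step 13**
Reactants: 24; 25 angelic acid
Product: 27 (1R)-3-(acetoxymethyl)-1-{(2R,3R)-2-[(1Z,4S)-4-(TBS-oxy)-2-methylhexa-1,5-dien-1-yl]-4-methylidene-5-oxooxolan-3-yl}but-3-en-1-yl (2Z)-2-methylbut-2-enoate, via mixed anhydride 26 (not isolated)
Conditions: 25, 2,4,6-trichlorobenzoyl chloride, Et3N, toluene, 23 °C; then 24, toluene, 80 °C
Reagents that add atoms: none
Why: Yamaguchi mixed-anhydride esterification without a nucleophilic catalyst acylates the only free hydroxyl (C8) with retention and keeps the Z geometry of the angelate, and the trans 6,12-lactone is favoured over the cis 8,12-isomer so translactonisation is not expected.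

**Step 14**
Reactants: 27
Product: 28 (1R)-3-(acetoxymethyl)-1-{(2R,3R)-2-[(1Z,4S)-4-hydroxy-2-methylhexa-1,5-dien-1-yl]-4-methylidene-5-oxooxolan-3-yl}but-3-en-1-yl (2Z)-2-methylbut-2-enoate
Conditions: HF·pyridine, pyridine/THF, 0 to 23 °C
Reagents that add atoms: none
Why: Fluoride-mediated silyl ether cleavage frees the C2 allylic alcohol while acetate, angelate and lactone are stable to buffered HF.

**Step 15**
Reactants: 28
Product: 29 CNP0151426.1, (2S,6R,7R,8R)-14-acetoxy-8-angeloyloxy-2-hydroxygermacra-1(10)E,4Z,11(13)-trien-12,6-olide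
Conditions: second-generation Hoveyda–Grubbs catalyst (15 mol %), 1,4-benzoquinone (30 mol %), toluene (1 mM), 80 °C
Reagents that add atoms: none
Why: Ring-closing metathesis of the vinyl carbinol onto the 1,1-disubstituted alkene closes the ten-membered ring as the ring-cis trisubstituted olefin (CIP E at C1=C10), helped by the free allylic hydroxyl and by the trans-fused lactone and Z C4=C5 olefin, with loss of ethylene.

**Compound list**
1 | acrolein | C=CC=O | starting material
2 | propargyl bromide | BrCC#C | starting material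
3 | (±)-hex-1-en-5-yn-3-ol | C#CCC(O)C=C | intermediate
4 | (S)-hex-1-en-5-yn-3-ol | C#CC[C@H](O)C=C | intermediate
5 | chelated Z-alkenylalane (cyclic aluminium alkoxide, not isolated) | C=C[C@@H]1CC(C)=C[Al](C)O1 | intermediate
6 | (3S,5Z)-6-iodo-5-methylhexa-1,5-dien-3-ol | I/C=C(/C)C[C@H](O)C=C | intermediate
7 | tert-butyl{[(3S,5Z)-6-iodo-5-methylhexa-1,5-dien-3-yl]oxy}dimethylsilane | I/C=C(/C)C[C@H](O[Si](C)(C)C(C)(C)C)C=C | intermediate
8 | Z-vinyllithium from 7 (not isolated) | [Li]/C=C(/C)C[C@H](O[Si](C)(C)C(C)(C)C)C=C | intermediate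
9 | (2Z,5S)-5-(TBS-oxy)-3-methylhepta-2,6-dienal | O=C/C=C(/C)C[C@H](O[Si](C)(C)C(C)(C)C)C=C | intermediate
10 | methyl propiolate | C#CC(=O)OC | starting material
11 | methylzinc acetylide of methyl propiolate (not isolated) | C[Zn]C#CC(=O)OC | intermediate
12 | methyl (4R,5Z,8S)-8-(TBS-oxy)-4-hydroxy-6-methyldeca-5,9-dien-2-ynoate | COC(=O)C#C[C@H](O)/C=C(/C)C[C@H](O[Si](C)(C)C(C)(C)C)C=C | intermediate
13 | methyl (2Z,4S,5Z,8S)-8-(TBS-oxy)-4-hydroxy-6-methyldeca-2,5,9-trienoate (not isolated) | COC(=O)/C=C\[C@H](O)/C=C(/C)C[C@H](O[Si](C)(C)C(C)(C)C)C=C | intermediate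
14 | (5S)-5-[(1Z,4S)-4-(TBS-oxy)-2-methylhexa-1,5-dien-1-yl]furan-2(5H)-one | O=C1O[C@H](/C=C(/C)C[C@H](O[Si](C)(C)C(C)(C)C)C=C)C=C1 | intermediate
15 | 1,3-dithiane | C1CSCSC1 | starting material
16 | 2-lithio-1,3-dithiane (not isolated) | [Li]C1SCCCS1 | intermediate
17 | lithium enolate of the trans conjugate adduct (not isolated) | [Li]OC1=C[C@H](C2SCCCS2)[C@@H](/C=C(/C)C[C@H](O[Si](C)(C)C(C)(C)C)C=C)O1 | intermediate
18 | (3R,4S,5R)-3-[(dimethylamino)methyl]-4-(1,3-dithian-2-yl)-5-[(1Z,4S)-4-(TBS-oxy)-2-methylhexa-1,5-dien-1-yl]oxolan-2-one (not isolated) | CN(C)C[C@@H]1C(=O)O[C@H](/C=C(/C)C[C@H](O[Si](C)(C)C(C)(C)C)C=C)[C@H]1C2SCCCS2 | intermediate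
19 | (4S,5R)-5-[(1Z,4S)-4-(TBS-oxy)-2-methylhexa-1,5-dien-1-yl]-4-(1,3-dithian-2-yl)-3-methylideneoxolan-2-one | C=C1C(=O)O[C@H](/C=C(/C)C[C@H](O[Si](C)(C)C(C)(C)C)C=C)[C@H]1C2SCCCS2 | intermediate
20 | (2R,3S)-2-[(1Z,4S)-4-(TBS-oxy)-2-methylhexa-1,5-dien-1-yl]-4-methylidene-5-oxooxolane-3-carbaldehyde | C=C1C(=O)O[C@H](/C=C(/C)C[C@H](O[Si](C)(C)C(C)(C)C)C=C)[C@H]1C=O | intermediate
21 | 3-chloro-2-(chloromethyl)prop-1-ene | ClCC(=C)CCl | starting material
22 | tributyl[2-(chloromethyl)prop-2-en-1-yl]stannane | CCCC[Sn](CCCC)(CCCC)CC(=C)CCl | intermediate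
23 | 2-[(tributylstannyl)methyl]prop-2-en-1-yl acetate | CCCC[Sn](CCCC)(CCCC)CC(=C)COC(C)=O | intermediate
24 | (4R,5R)-4-[(1R)-3-(acetoxymethyl)-1-hydroxybut-3-en-1-yl]-5-[(1Z,4S)-4-(TBS-oxy)-2-methylhexa-1,5-dien-1-yl]-3-methylideneoxolan-2-one | C=C1C(=O)O[C@H](/C=C(/C)C[C@H](O[Si](C)(C)C(C)(C)C)C=C)[C@H]1[C@H](O)CC(=C)COC(C)=O | intermediate
25 | angelic acid, (2Z)-2-methylbut-2-enoic acid | C/C=C(/C)C(=O)O | starting material
26 | angelic 2,4,6-trichlorobenzoic anhydride (not isolated) | C/C=C(/C)C(=O)OC(=O)c1c(Cl)cc(Cl)cc1Cl | intermediate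
27 | C8 angelate of 24 (C2–OTBS) | C=C1C(=O)O[C@H](/C=C(/C)C[C@H](O[Si](C)(C)C(C)(C)C)C=C)[C@H]1[C@H](OC(=O)/C(C)=C\C)CC(=C)COC(C)=O | intermediate
28 | seco-diene with free C2–OH (desilylated 27) | C=C1C(=O)O[C@H](/C=C(/C)C[C@H](O)C=C)[C@H]1[C@H](OC(=O)/C(C)=C\C)CC(=C)COC(C)=O | intermediate
29 | CNP0151426.1 | C=C1C(=O)O[C@@H]2/C=C(/C)C[C@H](O)/C=C(/COC(C)=O)C[C@@H](OC(=O)/C(C)=C\C)[C@@H]12 | target

**Step count and risks**
Total: 15 steps. Longest linear sequence: 13 steps (steps 1–9 and 12–15); steps 10–11 make stannane 23.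

Step 8 is the most likely to fail. The C6–H of butenolide 14 is both γ to the lactone carbonyl and allylic, so the basic dithianyl anion may deprotonate it (racemisation, decomposition) or add 1,2. The fallback uses a radical formyl-anion equivalent under neutral conditions and sets out from 14. Photocatalytic hydrogen-atom transfer with (n-Bu4N)4[W10O32] (2 mol %) in 1,3-dioxolane/MeCN under 390 nm light adds the dioxolanyl radical anti to the C6 substituent to give the trans dioxolanyl lactone F1. LDA in THF at −78 °C followed by Me2N=CH2+ I− gives the Mannich base F2. MeI then aq. NaHCO3 gives the α-methylene acetal F3. TESOTf/2,4,6-collidine in CH2Cl2 at 0 °C followed by water releases the aldehyde, and the route is rejoined at 20.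

Step 12 is the second risk. Aldehyde 20 can epimerise at C7 or shift its exocyclic olefin into the ring during a slow catalytic allylation, and the catalyst may be mismatched with the α-stereocentre. The fallback sets out from 20 and relies on substrate control plus inversion. A fast Hosomi–Sakurai addition of commercial 2-[(trimethylsilyl)methyl]allyl acetate (BF3·OEt2, CH2Cl2, −78 °C) is expected to favour the Felkin (8S) epimer, the 8-epi alcohol F4. Mitsunobu esterification of F4 with angelic acid 25 (PPh3, DIAD, toluene, 0 °C) inverts C8 and rejoins the route at 27.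

Step 15 is the third risk. The ring is strained, the new olefin is trisubstituted, and the α-methylene lactone can compete in metathesis. The fallback sets out from 28 and masks the enoate. Me2NH in THF at 0 °C gives the dimethylamine Michael adduct F5. Ring-closing metathesis of its camphorsulfonate salt (second-generation Hoveyda–Grubbs catalyst, toluene, 80 °C) gives the macrocyclic amine adduct F6. MeI then aq. NaHCO3 regenerates the methylene lactone and arrives at 29.

**Further compounds**
F1 | step 8 | (4S,5R)-4-(1,3-dioxolan-2-yl)-5-[(1Z,4S)-4-(TBS-oxy)-2-methylhexa-1,5-dien-1-yl]oxolan-2-one | O=C1C[C@H](C2OCCO2)[C@@H](/C=C(/C)C[C@H](O[Si](C)(C)C(C)(C)C)C=C)O1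
F2 | step 8 | (3R,4S,5R)-3-[(dimethylamino)methyl]-4-(1,3-dioxolan-2-yl)-5-[(1Z,4S)-4-(TBS-oxy)-2-methylhexa-1,5-dien-1-yl]oxolan-2-one | CN(C)C[C@@H]1C(=O)O[C@H](/C=C(/C)C[C@H](O[Si](C)(C)C(C)(C)C)C=C)[C@H]1C2OCCO2
F3 | step 8 | (4S,5R)-4-(1,3-dioxolan-2-yl)-5-[(1Z,4S)-4-(TBS-oxy)-2-methylhexa-1,5-dien-1-yl]-3-methylideneoxolan-2-one | C=C1C(=O)O[C@H](/C=C(/C)C[C@H](O[Si](C)(C)C(C)(C)C)C=C)[C@H]1C2OCCO2
F4 | step 12 | (4R,5R)-4-[(1S)-3-(acetoxymethyl)-1-hydroxybut-3-en-1-yl]-5-[(1Z,4S)-4-(TBS-oxy)-2-methylhexa-1,5-dien-1-yl]-3-methylideneoxolan-2-one | C=C1C(=O)O[C@H](/C=C(/C)C[C@H](O[Si](C)(C)C(C)(C)C)C=C)[C@H]1[C@@H](O)CC(=C)COC(C)=O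
F5 | step 15 | (11R)-13-(dimethylamino)-11,13-dihydro derivative of 28 | CN(C)C[C@@H]1C(=O)O[C@H](/C=C(/C)C[C@H](O)C=C)[C@H]1[C@H](OC(=O)/C(C)=C\C)CC(=C)COC(C)=O
F6 | step 15 | (11R)-13-(dimethylamino)-11,13-dihydro derivative of 29 | CN(C)C[C@@H]1C(=O)O[C@@H]2/C=C(/C)C[C@H](O)/C=C(/COC(C)=O)C[C@@H](OC(=O)/C(C)=C\C)[C@@H]12
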